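All runs are simulated for an exercise.

Time was what I had to work with: 98 min of readings on the east, south-west and north flasks, and the north-west run to foretell at 98 min.

| setting | east | south-west | north | north-west |
|---|---|---|---|---|
| substrate | 0.120 M | 0.120 M | 0.120 M | 0.120 M |
| partner | 0.240 M | 0.120 M | 0.240 M | 0.0370 M |
| free catalyst | 0.00600 M | 0.00600 M | 0.00300 M | 0.00600 M |
| time |  |  |  | 98 min |

| east run: time / min | east run: [substrate] / M | south-west run: time / min | south-west run: [substrate] / M | north run: time / min | north run: [substrate] / M |
|---|---|---|---|---|---|
| 14 | 0.1084 | 14 | 0.1120 | 14 | 0.1143 |
| 28 | 0.0985 | 28 | 0.1048 | 28 | 0.1080 |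
| 42 | 0.0902 | 42 | 0.0993 | 42 | 0.1036 |
| 56 | 0.0830 | 56 | 0.0944 | 56 | 0.0985 |
| 70 | 0.0780 | 70 | 0.0895 | 70 | 0.0947 |
| 84 | 0.0725 | 84 | 0.0863 | 84 | 0.0915 |
| 98 | 0.0696 | 98 | 0.0832 | 98 | 0.0879 |

(standard deviation of a reading: 4 × 10⁻⁴ M)

1. reaction order in [partner] at the outset, round the charge of the east run, defined at two percent of the substrate turned into product
2. reaction order in [free catalyst] at the outset, round the charge of the east run, defined at two percent of the substrate turned into product
3. substrate in the north-west run at 98 min, as a share of the substrate charged

- Overall: substrate + partner -> product, with free catalyst as catalyst.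
- Constant volume, constant temperature.
- The analysis sees a species whether free or bound.
- "The second partner" is partner.
- An order is taken over about fifteen percent of the charge, up and down.

Over the first 14 min, the north run, with half the catalyst of the east run, lost 0.00570 M of substrate against 0.0116 M, so I put the order in free catalyst at 1.03. The same window gave a mean rate of 8.29 × 10⁻⁴ M/min in the east run and 5.71 × 10⁻⁴ M/min in the south-west run, which has half the partner. That is a factor of 1.45, not the 2 of plain proportion.

I therefore let the rate follow R/(K+R), with R the partner concentration. The factor gave K = 0.196 M, the half-speed partner level: the R at which the rate stands at half its ceiling. The order in partner is then K/(K+R), or 0.450 at the east charge.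

Next I needed a speed constant A, the rate divided by [substrate]·R/(K+R). The first window of the south-west run, taken at its mean concentrations, gave A = 0.0133 /min. In the north-west run the partner is the limiting reagent, with 0.0370 M charged, less than the 0.120 M of substrate. The charge held steady for 98 min gave 0.0247 M turned, which is 66.8% of that partner, so holding the partner steady was a poor assumption. I put this first answer back, taking the mean levels at half of it, and got 0.0156 M.

The weak link was A, read from 14 min and used for 98 min. The whole south-west run gave 0.0108 /min, a lower value. One more round with it gave 0.0154 M turned, leaving 87.2% of the substrate.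

The forecast, reasoning that “This suggests saturation”, differed slightly from my figures. It gave 0.5 (0.35 to 0.68) for the partner order, 0.95 (0.8 to 1.05) for the catalyst order, and 86.5% (84.5% to 88.5%) for the substrate left.

The simulation gave 0.44, 0.99 and 86.4%, each inside the forecast's range.

    free catalyst + substrate + partner → product + free catalyst (12.06 /M²/min)
    free catalyst + product → spent catalyst + product (0.4722 /M/min)
    free catalyst + partner ⇌ idle catalyst-reagent complex, settled at all times (5.530 /M)

The order in partner round the east charge stands at 0.44 because free catalyst and partner tie up as idle catalyst-reagent complex; the same run without that step gives 1.0. My K of 0.196 M had put that order at 0.450. Carried to the north-west run, the same K had given 0.0154 M turned, and the simulation's 86.4% of substrate left means 0.0163 M turned.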